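**Plan**

- Cuts (bridge carbons numbered C1' on ring A to C14' on ring B): the three O–Me groups; then the C2'–C3' bond, taken back to a C2'=C3' alkene and, by putting SO2 back between these two carbons, to a 22-membered cyclic sulfone; then the two C–S bonds (bis-mesylate plus sulfide); then C13'–C14' (Wittig) and the diaryl ether C–O bond (Ullmann).
- Forward: ring A phenol and ring B bromo aldehyde are joined through the ether oxygen, and the 12-carbon arm is grown from the ring B aldehyde. The two primary alcohols are then tied through sulfur into a 22-membered thiacycle, which is oxidized and contracted by a Ramberg–Bäcklund reaction to the 21-membered carbocycle; hydrogenation and demethylation finish.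
- Enabling feature: C2' and C3' are two unsubstituted CH2 groups of the polymethylene bridge, one carbon away from ring A and far from ring B. Both can sit on sulfur as primary carbons, and either α-halogenation of the sulfone leads to the same alkene, so one sulfur atom can be placed between them and expelled again.
- The carbocyclic 21-membered ring is therefore never closed by a C–C macrocyclization; it is cut out of an easily closed thiacycle by loss of one atom.
- Stereochemistry: the target has no stereocentre and no alkene; the two alkenes made on the way are hydrogenated, so their geometry is not controlled.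

Key step: step 10

Assumption: the three starting materials (the dimethoxyphenethyl alcohol, the bromo-hydroxy-methoxybenzaldehyde and 11-bromoundecan-1-ol) are taken as commercial.

**Route**

Step 1
Reactants: 1 2-(3,5-dimethoxyphenyl)ethan-1-ol
Product: 2 3-(2-hydroxyethyl)-5-methoxyphenol
Conditions: NaSEt (2.5 equiv), DMF, 140 °C; then 1 M HCl
Reagents that add atoms: none
Why: Thiolate demethylation (SN2 at the methyl carbon) should stop after one ether, because the phenoxide formed makes the second methoxy group a far poorer leaving group, and the primary alcohol is inert to thiolate.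

Step 2
Reactants: 3 3-bromo-2-hydroxy-5-methoxybenzaldehyde
Product: 4 3-bromo-2,5-dimethoxybenzaldehyde
Conditions: MeI, K2CO3, DMF, rt
Reagents that add atoms: iodomethane, CI
Why: Williamson ether synthesis on the acidic salicylaldehyde phenol, which caps the OH next to bromine so that it cannot compete as a nucleophile in step 3.

Step 3
Reactants: 2 3-(2-hydroxyethyl)-5-methoxyphenol (1.2 equiv); 4 3-bromo-2,5-dimethoxybenzaldehyde
Product: 5 3-[3-(2-hydroxyethyl)-5-methoxyphenoxy]-2,5-dimethoxybenzaldehyde
Conditions: CuI (10 mol %), N,N-dimethylglycine hydrochloride (30 mol %), Cs2CO3, 1,4-dioxane, 100 °C, Ar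
Reagents that add atoms: none
Why: Ligand-accelerated Ullmann diaryl ether synthesis, in which only the phenoxide of 2 forms with carbonate and couples at the C–Br bond of 4; the aliphatic OH is not arylated under these conditions and the non-enolizable aldehyde is tolerated.

Step 4
Reactants: 6 11-bromoundecan-1-ol
Product: 7 (11-hydroxyundecyl)triphenylphosphonium bromide
Conditions: PPh3, MeCN, reflux
Reagents that add atoms: triphenylphosphine, c1ccc(cc1)P(c1ccccc1)c1ccccc1
Why: SN2 quaternization of the primary bromide by the phosphine; the hydroxyl group does not interfere.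

Step 5
Reactants: 5 3-[3-(2-hydroxyethyl)-5-methoxyphenoxy]-2,5-dimethoxybenzaldehyde; 7 (11-hydroxyundecyl)triphenylphosphonium bromide (2.2 equiv)
Product: 9 (Z)-12-{3-[3-(2-hydroxyethyl)-5-methoxyphenoxy]-2,5-dimethoxyphenyl}dodec-11-en-1-ol, via alkoxide ylide 8 (not isolated)
Conditions: 7, NaN(SiMe3)2 (4.4 equiv), THF, 0 °C; then 5, −78 °C to rt; then H2O
Reagents that add atoms: none
Why: Wittig olefination with the non-stabilized ylide 8 (two equivalents of base per salt, one for the OH and one for the α-CH2) joins the 11-carbon arm to the ring B aldehyde carbon; the free OH of 5 is only deprotonated, and the expected mainly Z geometry is of no consequence.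

Step 6
Reactants: 9 (Z)-12-{3-[3-(2-hydroxyethyl)-5-methoxyphenoxy]-2,5-dimethoxyphenyl}dodec-11-en-1-ol
Product: 10 12-{3-[3-(2-hydroxyethyl)-5-methoxyphenoxy]-2,5-dimethoxyphenyl}dodecan-1-ol
Conditions: H2 (1 atm), Pd/C (10 wt % Pd on carbon), EtOAc, rt
Reagents that add atoms: none
Why: Catalytic hydrogenation saturates the styrene-type alkene, which could otherwise react with the oxidant of step 9 or the carbene-forming halogen donor of step 10, and leaves aryl ethers and alcohols untouched.

Step 7
Reactants: 10 12-{3-[3-(2-hydroxyethyl)-5-methoxyphenoxy]-2,5-dimethoxyphenyl}dodecan-1-ol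
Product: 11 12-{3-[3-(2-mesyloxyethyl)-5-methoxyphenoxy]-2,5-dimethoxyphenyl}dodecyl methanesulfonate
Conditions: MsCl (2.5 equiv), Et3N (3 equiv), CH2Cl2, 0 °C
Reagents that add atoms: methanesulfonyl chloride, CS(Cl)(=O)=O
Why: Sulfonylation of both primary alcohols turns them into leaving groups of equal reactivity, so no differentiation of the two ends is needed.

Step 8
Reactants: 11 12-{3-[3-(2-mesyloxyethyl)-5-methoxyphenoxy]-2,5-dimethoxyphenyl}dodecyl methanesulfonate
Product: 14 22-membered macrocyclic sulfide (ring A–CH2CH2–S–(CH2)12–ring B; rings joined by the ether oxygen; three OMe), via ring-A-side sodium thiolate 12 (not isolated), via chain-end sodium thiolate 13 (not isolated)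
Conditions: Na2S·9H2O (1.05 equiv), DMF, 50 °C, Ar; syringe-pump co-addition of 11 and the sulfide (final concentration about 2 mM)
Reagents that add atoms: sodium sulfide (used as Na2S·9H2O), [Na+].[Na+].[S-2]
Why: Double SN2 thioetherification, in which sulfide displaces one mesylate to give thiolate 12 or 13 and this closes the 22-membered ring on the other mesylate under high dilution; thiolate is a strong nucleophile and a weak base, so substitution should outrun E2 even at the 2-arylethyl position, and both thiolates give the same ring.

Step 9
Reactants: 14 22-membered macrocyclic sulfide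
Product: 15 22-membered macrocyclic sulfone (ring A–CH2CH2–SO2–(CH2)12–ring B)
Conditions: (NH4)6Mo7O24·4H2O (10 mol %), 30 % aq. H2O2 (5 equiv), EtOH–THF, 0 °C to rt
Reagents that add atoms: hydrogen peroxide, OO
Why: Molybdate-catalysed peroxide oxidation takes the dialkyl sulfide through the sulfoxide to the sulfone without touching the electron-rich arenes.

Step 10
Reactants: 15 22-membered macrocyclic sulfone
Product: 19 21-membered macrocyclic alkene C2'=C3' (E/Z mixture; trimethyl ether), via C3'-bromo sulfone 16 (not isolated), via C2'-bromo sulfone 17 (not isolated), via episulfone 18 (not isolated)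
Conditions: KOH/Al2O3, CBr2F2, t-BuOH–CH2Cl2, 5 °C to rt
Reagents that add atoms: none
Why: KOH on alumina deprotonates one α-CH2 of sulfone 15 and the carbanion takes bromine from CBr2F2 to give α-bromo sulfone 16 or 17; deprotonation at the other α-carbon and intramolecular SN2 displacement of bromide (a 1,3-elimination) form the C2'–C3' bond, and cheletropic loss of SO2 from episulfone 18, driven by the strain of the three-membered ring, leaves alkene 19. The closest known reaction type is the one-flask Ramberg–Bäcklund ring contraction of macrocyclic dialkyl sulfones to cycloalkenes, as used for cyclophanes. The bond-forming event closes two rings at once: the thiirane 1,1-dioxide by a 3-exo-tet closure and, through the same bond, the 21-membered carbocycle of the target, which arises by transannular closure inside the 22-membered thiacycle and so pays no macrocyclization entropy of its own. No stereocentre survives, since the bromine-bearing carbon and the two episulfone carbons are transient and the E/Z mixture of 19 is erased by hydrogenation in step 11. The selectivity needed is one halogenation at a sulfone α-carbon followed by ring closure faster than a second halogenation; the heterogeneous base with the mild bromine donor CBr2F2 suits sulfones with two primary α-carbons, either bromo regioisomer gives the same episulfone, the other C–H bonds of 15 (benzylic CH2, aryl C–H) are many pK units less acidic, and the aryl ethers are inert to base.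

Step 11
Reactants: 19 21-membered macrocyclic alkene (E/Z mixture)
Product: 20 target trimethyl ether (saturated 21-membered macrocycle; ring A 5-OMe; ring B 2,5-di-OMe)
Conditions: H2 (1 atm), Pd/C (10 wt % Pd on carbon), EtOAc–EtOH, rt
Reagents that add atoms: none
Why: Catalytic hydrogenation of the isolated 1,2-disubstituted ring alkene removes the last unsaturation outside the arenes, so both alkene isomers converge on one compound.

Step 12
Reactants: 20 target trimethyl ether
Product: 21 target CNP0393720.0 (macrocyclic diaryl ether triphenol)
Conditions: BBr3 (6 equiv), CH2Cl2, −78 °C to rt; aqueous work-up under Ar with Na2S2O4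
Reagents that add atoms: none
Why: Lewis-acid cleavage of the three aryl methyl ethers (O-coordination to boron, then SN2 by bromide at methyl) cannot touch the diaryl ether, which has no sp3 C–O carbon, and the reductive work-up should keep the hydroquinone ring from oxidizing to the quinone.

**Compound list**

1 | 2-(3,5-dimethoxyphenyl)ethan-1-ol | COc1cc(CCO)cc(OC)c1 | starting material
2 | 3-(2-hydroxyethyl)-5-methoxyphenol | COc1cc(O)cc(CCO)c1 | intermediate
3 | 3-bromo-2-hydroxy-5-methoxybenzaldehyde | COc1cc(Br)c(O)c(C=O)c1 | starting material
4 | 3-bromo-2,5-dimethoxybenzaldehyde | COc1cc(Br)c(OC)c(C=O)c1 | intermediate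
5 | 3-[3-(2-hydroxyethyl)-5-methoxyphenoxy]-2,5-dimethoxybenzaldehyde | COc1cc(CCO)cc(Oc2cc(OC)cc(C=O)c2OC)c1 | intermediate
6 | 11-bromoundecan-1-ol | OCCCCCCCCCCCBr | starting material
7 | (11-hydroxyundecyl)triphenylphosphonium bromide | OCCCCCCCCCCC[P+](c1ccccc1)(c1ccccc1)c1ccccc1.[Br-] | intermediate
8 | sodium 11-(triphenylphosphoranylidene)undecan-1-olate (alkoxide ylide) | [Na+].[O-]CCCCCCCCCC[CH-][P+](c1ccccc1)(c1ccccc1)c1ccccc1 | intermediate (not isolated)
9 | (Z)-12-{3-[3-(2-hydroxyethyl)-5-methoxyphenoxy]-2,5-dimethoxyphenyl}dodec-11-en-1-ol | COc1cc(CCO)cc(Oc2cc(OC)cc(/C=C\CCCCCCCCCCO)c2OC)c1 | intermediate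
10 | 12-{3-[3-(2-hydroxyethyl)-5-methoxyphenoxy]-2,5-dimethoxyphenyl}dodecan-1-ol | COc1cc(CCO)cc(Oc2cc(OC)cc(CCCCCCCCCCCCO)c2OC)c1 | intermediate
11 | 12-{3-[3-(2-mesyloxyethyl)-5-methoxyphenoxy]-2,5-dimethoxyphenyl}dodecyl methanesulfonate | COc1cc(CCOS(C)(=O)=O)cc(Oc2cc(OC)cc(CCCCCCCCCCCCOS(C)(=O)=O)c2OC)c1 | intermediate
12 | sodium thiolate at the ring A arm, mesylate kept at the chain end | COc1cc(CC[S-])cc(Oc2cc(OC)cc(CCCCCCCCCCCCOS(C)(=O)=O)c2OC)c1.[Na+] | intermediate (not isolated)
13 | sodium thiolate at the chain end, mesylate kept at the ring A arm | COc1cc(CCOS(C)(=O)=O)cc(Oc2cc(OC)cc(CCCCCCCCCCCC[S-])c2OC)c1.[Na+] | intermediate (not isolated)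
14 | 22-membered macrocyclic sulfide, sulfur between C2' and C3', three OMe | COc1cc2cc(c1)Oc1cc(OC)cc(c1OC)CCCCCCCCCCCCSCC2 | intermediate
15 | 22-membered macrocyclic sulfone (S,S-dioxide of 14) | COc1cc2cc(c1)Oc1cc(OC)cc(c1OC)CCCCCCCCCCCCS(=O)(=O)CC2 | intermediate
16 | α-bromo sulfone, bromine on C3' (racemic) | COc1cc2cc(c1)Oc1cc(OC)cc(c1OC)CCCCCCCCCCCC(Br)S(=O)(=O)CC2 | intermediate (not isolated)
17 | α-bromo sulfone, bromine on C2' (racemic) | COc1cc2cc(c1)Oc1cc(OC)cc(c1OC)CCCCCCCCCCCCS(=O)(=O)C(Br)C2 | intermediate (not isolated)
18 | episulfone: thiirane 1,1-dioxide spanning C2' and C3' of the 21-membered carbocycle (cis/trans mixture, racemic) | COc1cc2cc(c1)Oc1cc(OC)cc(c1OC)CCCCCCCCCCCC3C(C2)S3(=O)=O | intermediate (not isolated)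
19 | 21-membered macrocyclic alkene C2'=C3', trimethyl ether (E/Z mixture, geometry not specified) | COc1cc2cc(c1)Oc1cc(OC)cc(c1OC)CCCCCCCCCCCC=CC2 | intermediate
20 | target trimethyl ether (saturated 21-membered macrocycle) | COc1cc2cc(c1)Oc1cc(OC)cc(c1OC)CCCCCCCCCCCCCC2 | intermediate
21 | target CNP0393720.0 | Oc1cc2cc(c1)Oc1cc(O)cc(c1O)CCCCCCCCCCCCCC2 | target

**Step count and risks**

Total steps: 12. Longest linear sequence: 10 steps (step 1 or 2, then steps 3, 5, 6, 7, 8, 9, 10, 11, 12).

Steps most likely to fail:

1. Step 8. Intermolecular S-alkylation may give oligomers, a second sulfide may attack the remaining mesylate before ring closure, or E2 may occur at the 2-arylethyl mesylate. The fallback sets out from 11 and comes back at 14. Compound 11 is treated with one equivalent of KSAc in DMF at rt, which should give the two regioisomeric monothioacetates: the ring-A-arm thioacetate with the chain-end mesylate intact F1 and the chain-end thioacetate with the ring-A-arm mesylate intact F2. These are separated together from unchanged 11 (recycled) and from the bis-thioacetate. The mixture of F1 and F2 is then added slowly to K2CO3 in MeOH–THF at 50 °C under argon. Methanolysis unmasks exactly one thiolate per molecule, and the now strictly unimolecular ring closure gives 14 from either isomer.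

2. Step 10. A second halogenation may overtake ring closure, or difluorocarbene may add to the new alkene. The fallback sets out from 10 and comes back at 19, bypassing steps 7 to 10. Diol 10 is oxidized with Dess–Martin periodinane in CH2Cl2 to 12-{3-[3-(2-oxoethyl)-5-methoxyphenoxy]-2,5-dimethoxyphenyl}dodecanal F3, which is used at once. Intramolecular McMurry coupling with low-valent titanium (TiCl3(DME)1.5, Zn–Cu couple, DME, reflux, syringe-pump addition) joins the same two carbons as a C=C bond and gives 19 directly.

3. Step 3. Coupling at the aryl bromide hindered by the ortho-methoxy group may be slow, allowing protodebromination or oxidation of the phenol to compete. The fallback sets out from 4 and comes back at 5, with the polarity of the coupling reversed. Miyaura borylation of 4 (B2pin2, PdCl2(dppf), KOAc, dioxane, 80 °C) gives 2,5-dimethoxy-3-(4,4,5,5-tetramethyl-1,3,2-dioxaborolan-2-yl)benzaldehyde F4. Cleavage with NaIO4 and NH4OAc in acetone–water gives (3-formyl-2,5-dimethoxyphenyl)boronic acid F5. Chan–Lam coupling of F5 with phenol 2 (Cu(OAc)2, pyridine, 4 Å molecular sieves, CH2Cl2, air, rt) then gives 5.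

Further compounds
F1 | step 8 | S-{2-[3-(3-{12-[(methylsulfonyl)oxy]dodecyl}-2,5-dimethoxyphenoxy)-5-methoxyphenyl]ethyl} ethanethioate | COc1cc(CCSC(C)=O)cc(Oc2cc(OC)cc(CCCCCCCCCCCCOS(C)(=O)=O)c2OC)c1
F2 | step 8 | S-(12-{3-[3-(2-mesyloxyethyl)-5-methoxyphenoxy]-2,5-dimethoxyphenyl}dodecyl) ethanethioate | COc1cc(CCOS(C)(=O)=O)cc(Oc2cc(OC)cc(CCCCCCCCCCCCSC(C)=O)c2OC)c1
F3 | step 10 | 12-{3-[3-(2-oxoethyl)-5-methoxyphenoxy]-2,5-dimethoxyphenyl}dodecanal | COc1cc(CC=O)cc(Oc2cc(OC)cc(CCCCCCCCCCCC=O)c2OC)c1
F4 | step 3 | 2,5-dimethoxy-3-(4,4,5,5-tetramethyl-1,3,2-dioxaborolan-2-yl)benzaldehyde | COc1cc(B2OC(C)(C)C(C)(C)O2)c(OC)c(C=O)c1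
F5 | step 3 | (3-formyl-2,5-dimethoxyphenyl)boronic acid | COc1cc(B(O)O)c(OC)c(C=O)c1
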